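3 readings are asked of the flask, each an amount of monomer in chains, and two earlier runs with smaller initiator charges stand beside it.

in all of them: solid monomer 20 mM

|  | initiator | remark | time |
|---|---|---|---|
| dawn | 34 µM | run made earlier |  |
| noon | 51 µM | run made earlier |  |
| flask | 68 µM |  | 1.0 h |

- dawn (time / min: monomer in chains / %): 5.00: 0; 12.0: 0.2; 25.0: 1.6; 60.0: 5.4
- noon (time / min: monomer in chains / %): 5.00: 0.3; 12.0: 0.2; 25.0: 2.0; 60.0: 6.6

(scatter of a reading: 0.3 percentage points)

1. amount of monomer in chains in percent of the solid monomer charged, at 6.0 min, 20 min and 1.0 h

- solid, in amounts per volume of the solution: solid monomer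
- at the start none of the solid monomer is in solution
- a reading or a percentage of monomer in chains counts all its forms, free or not

Dawn and noon share their solid monomer charge and differ in initiator. Noon's charge is 1.50 times dawn's, but its last reading is 1.22 times dawn's, a ratio that carries the scatter of both readings and stands close to the square root of the charge ratio, 1.22. This reckoning takes that square root as a working rule and applies it from noon to the flask:

root factor = √(flask charge / noon charge) = 1.15

This root factor, the square root of the ratio of two initiator charges, by which a reading at a given time passes from one run to another of equal solid monomer charge, differs little from unity. The noon reading can therefore stand as the large part, and only the correction needs reckoning: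

correction at 1.0 h = noon reading × (root factor − one) = 1 percentage point

flask at 1.0 h = 6.6% + correction = 7.60%

Noon has no reading at 20 min, but a straight line between its readings at 12.0 min and 25.0 min gives 1.31%, and the root factor raises this to 1.51%. At 5.00 min the runs read 0% and 0.3%, each within 0.3 points of zero, so this reckoning puts the flask below 0.3 points at 6.0 min.

The weak link is the single noon reading. Dawn's reading, with its own root factor of 1.41, gives 7.64% at 1.0 h, by way of a different measurement.

The forecast gives 0.1%, 1.6% and 7.6%, holding that “the rate goes as the square root of initiator”. Its value at 20 min stands above this reckoning's.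

The flask gives 0.141%, 1.31% and 7.78%, and the forecast holds within its margin.

    free monomer + monomer in chains ⇌ idle adduct, settled at all times (K = 100 M⁻¹)
    solid monomer ⇌ free monomer, rate k2*(cs2 - [free monomer]) while solid is left; crystals form when [free monomer] > cs2 (solubility = 8.20 mM, k = 0.0300 min⁻¹)
    free monomer + initiating radical → growing radical + monomer in chains (k = 3.70 × 10⁵ M⁻¹ s⁻¹)
    2 growing radical → dead chain (k = 1.10 × 10⁶ M⁻¹ s⁻¹)
    initiator → 2 initiating radical (k = 7.10 × 10⁻⁴ min⁻¹)
    free monomer + growing radical → monomer in chains + growing radical, rate k6*[growing radical]*[free monomer] (k = 2.50 × 10⁵ M⁻¹ min⁻¹)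

Divided by the root factor, the flask's 7.78% becomes 6.77%, beside noon's reading of 6.6%, and a square root of the same form, taken of the initiator left in the flask at 10.0 h over that at 0.100 h, takes the flask's growing radical from 2.70 × 10⁻⁵ mM to 2.19 × 10⁻⁵ mM, where the flask holds 2.19 × 10⁻⁵ mM. At 0.350 h the passing of free monomer into monomer in chains, a pseudo-first-order step, gives free monomer a half-life of 1.7 h, whereas initiator's half-life by its own step is longer at 16 h, and at 1.00 h the flask keeps 96% of its initiator.

The runs come from a simulation for substances that don't exist; scatter was added.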